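The trans array O1–C2(aryl)/C3–OH of ring C is the retron of hydroboration of a 2-aryl-4H-chromene, so the C2–C3 bond is disconnected as an alkene. Ring-closing metathesis joins C2 to C3 and closes ring C in one operation. C2 is held as an aryl α-arylvinyl ether, made by methylenation of a plain aryl benzoate that brings O1–C2 and ring B. C3 is held as a styryl group on the C4 diarylmethine. The precursor has no ring C and a single stereocentre, C4, set by BINOL-catalysed styrylboronate addition to an o-quinone methide. C4 later sends borane to the opposite face, which fixes C3 and C2 together.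

Key step: step 7

Assumption: (S)-3,3'-dibromo-BINOL is taken to give the (S)-methine in step 4; if the sense of induction is the reverse, the (R)-catalyst is used and nothing else changes.

Step 1
Reactants: 1 2-methoxybenzene-1,3-diol
Product: 2 1,3-bis(benzyloxy)-2-methoxybenzene
Conditions: BnBr (2.3 equiv), K2CO3, DMF, 60 °C
Reagents that add atoms: benzyl bromide BrCc1ccccc1
Why: Williamson etherification masks both phenols as benzyl ethers that fall in the final hydrogenolysis while the methyl ether stays.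

Step 2
Reactants: 2 1,3-bis(benzyloxy)-2-methoxybenzene
Product: 3 1,3-bis(benzyloxy)-4-bromo-2-methoxybenzene
Conditions: NBS (1.0 equiv), MeCN, 0 °C to rt
Reagents that add atoms: N-bromosuccinimide O=C1CCC(=O)N1Br
Why: Electrophilic aromatic bromination should go to C4, ortho to one benzyloxy group and para to the other, because the flanked central methoxy group is twisted out of conjugation and directs weakly.

Step 3
Reactants: 3 1,3-bis(benzyloxy)-4-bromo-2-methoxybenzene; 4 4-(benzyloxy)-2-hydroxybenzaldehyde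
Product: 8 racemic 5-(benzyloxy)-2-{[2,4-bis(benzyloxy)-3-methoxyphenyl](ethoxy)methyl}phenol, via aryllithium 5 (not isolated), via sodium phenoxide 6 (not isolated), via benzhydrol 7 (not isolated)
Conditions: 3, n-BuLi (1.05 equiv), THF, −78 °C; 4, NaH (1.05 equiv), THF, 0 °C, cannulated in, −78 to 0 °C; then EtOH, p-TsOH·H2O (2.2 equiv), 0 °C to rt; NaHCO3 work-up
Reagents that add atoms: ethanol CCO
Why: Bromine–lithium exchange at low temperature outruns benzylic deprotonation, the aryllithium adds 1,2 to the aldehyde of the preformed phenoxide, and the doubly activated benzhydrol ionises under mild acid and is trapped by ethanol (SN1 etherification), its racemic centre being erased in step 4.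

Step 4
Reactants: 8 racemic 5-(benzyloxy)-2-{[2,4-bis(benzyloxy)-3-methoxyphenyl](ethoxy)methyl}phenol; 9 (E)-2-phenylethenylboronic acid
Product: 12 5-(benzyloxy)-2-{(1S,2E)-1-[2,4-bis(benzyloxy)-3-methoxyphenyl]-3-phenylprop-2-en-1-yl}phenol, via diethyl styrylboronate 10 (not isolated), via o-quinone methide 11 (not isolated)
Conditions: 9, EtOH, toluene, 4 Å MS, then evaporation; 8, (S)-3,3'-Br2-BINOL (10 mol %), toluene, 4 Å MS, rt
Reagents that add atoms: none
Why: Chiral-diol-catalysed alkenylboronate addition to an o-quinone methide, in which exchange of ethoxide for BINOL gives a more Lewis acidic boronate that expels ethanol from 8, binds the carbonyl oxygen of 11 and hands the styryl group to the exocyclic carbon through a closed transition state, so that the catalyst sets the future C4 as S.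

Step 5
Reactants: 12 5-(benzyloxy)-2-{(1S,2E)-1-[2,4-bis(benzyloxy)-3-methoxyphenyl]-3-phenylprop-2-en-1-yl}phenol; 13 3,4-bis(benzyloxy)benzoic acid
Product: 14 5-(benzyloxy)-2-{(1S,2E)-1-[2,4-bis(benzyloxy)-3-methoxyphenyl]-3-phenylprop-2-en-1-yl}phenyl 3,4-bis(benzyloxy)benzoate
Conditions: DCC, DMAP (cat.), CH2Cl2, 0 °C to rt
Reagents that add atoms: none
Why: Steglich esterification joins ring B and the future C2 to O1 under near-neutral conditions that leave the diarylmethine untouched.

Step 6
Reactants: 14 5-(benzyloxy)-2-{(1S,2E)-1-[2,4-bis(benzyloxy)-3-methoxyphenyl]-3-phenylprop-2-en-1-yl}phenyl 3,4-bis(benzyloxy)benzoate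
Product: 15 4-(benzyloxy)-2-({1-[3,4-bis(benzyloxy)phenyl]ethenyl}oxy)-1-{(1S,2E)-1-[2,4-bis(benzyloxy)-3-methoxyphenyl]-3-phenylprop-2-en-1-yl}benzene
Conditions: Cp2Ti(μ-CH2)(μ-Cl)AlMe2 (Tebbe reagent, 1.5 equiv), pyridine (cat.), toluene/THF, −40 °C to rt; aq NaOH quench; basic alumina
Reagents that add atoms: Tebbe reagent Cp2Ti(μ-CH2)(μ-Cl)AlMe2 C[Al-]1(C)C[Ti](C2C=CC=C2)(C2C=CC=C2)[Cl+]1
Why: Tebbe methylenation, for which aryl benzoates are standard substrates, should turn the ester carbonyl into the 1,1-disubstituted enol ether through an oxatitanacyclobutane without touching the styryl alkene, the benzyl ethers or the stereocentre.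

Step 7
Reactants: 15 4-(benzyloxy)-2-({1-[3,4-bis(benzyloxy)phenyl]ethenyl}oxy)-1-{(1S,2E)-1-[2,4-bis(benzyloxy)-3-methoxyphenyl]-3-phenylprop-2-en-1-yl}benzene
Product: 16 (4S)-7-(benzyloxy)-2-[3,4-bis(benzyloxy)phenyl]-4-[2,4-bis(benzyloxy)-3-methoxyphenyl]-4H-chromene
Conditions: RuCl2(=CHPh)(PCy3)(H2IMes) (second-generation Grubbs catalyst, 10 mol %), 1,4-benzoquinone (20 mol %), toluene (0.005 M), 80 °C, argon
Reagents that add atoms: none
Why: The ruthenium alkylidene first exchanges with the styryl alkene to place ruthenium on C3, this alkylidene adds to the enol ether intramolecularly in a [2+2] step, and cycloreversion gives the C2=C3 bond and a ruthenium methylidene that carries the chain and frees styrene. The closest known reaction type is enol ether–olefin ring-closing metathesis, used for cyclic enol ethers such as 4H-chromenes, 2-substituted benzofurans and C1-substituted glycals made from methylenated esters. Ring C closes as a six-membered ring with both alkene carbons endocyclic, helped by the ortho arrangement of the two arms on ring A, while high dilution disfavours dimerisation. No stereocentre is formed, C4 is only carried through, and the planar C2=C3 bond made here is what lets C4 control C3 and C2 in step 8. The step needs initiation at the styryl group instead of Fischer carbene formation at the enol ether, which the 1,1-disubstitution of the enol ether secures. It also needs the doubly benzylic, allylic C4–H to stay in place, so 1,4-benzoquinone is added to intercept ruthenium hydrides that would move the double bond.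

Step 8
Reactants: 16 (4S)-7-(benzyloxy)-2-[3,4-bis(benzyloxy)phenyl]-4-[2,4-bis(benzyloxy)-3-methoxyphenyl]-4H-chromene
Product: 18 (2R,3S,4S)-7-(benzyloxy)-2-[3,4-bis(benzyloxy)phenyl]-4-[2,4-bis(benzyloxy)-3-methoxyphenyl]-3,4-dihydro-2H-chromen-3-ol, via C3 alkylborane 17 (not isolated)
Conditions: BH3·THF (3 equiv), THF, 0 °C to rt; then 3 M NaOH, 30% H2O2, 0 °C
Reagents that add atoms: hydrogen peroxide OO
Why: Hydroboration–oxidation of a cyclic enol ether, in which boron goes to C3 (remote from O1 and the C2 aryl group), H and B add syn from the face opposite the pseudoaxial C4 aryl group, and oxidation with retention should give the 2,3-trans-3,4-trans alcohol, C3 and C2 both being set by C4.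

Step 9
Reactants: 18 (2R,3S,4S)-7-(benzyloxy)-2-[3,4-bis(benzyloxy)phenyl]-4-[2,4-bis(benzyloxy)-3-methoxyphenyl]-3,4-dihydro-2H-chromen-3-ol
Product: 19 (2R,3S,4R)-2-(3,4-dihydroxyphenyl)-4-(2,4-dihydroxy-3-methoxyphenyl)-3,4-dihydro-2H-chromene-3,7-diol
Conditions: H2 (1 atm), Pd(OH)2/C, degassed THF/MeOH, rt
Reagents that add atoms: none
Why: Hydrogenolysis of the five benzyl ethers, routine for benzylated flavan-3-ols, should leave the methyl ether, ring C and the three stereocentres untouched, the C4 descriptor changing from S to R only because the CIP ranking of its two aryl substituents changes.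

Compound list
1 | 2-methoxybenzene-1,3-diol | COc1c(O)cccc1O | starting material
2 | 1,3-bis(benzyloxy)-2-methoxybenzene | COc1c(OCc2ccccc2)cccc1OCc1ccccc1 | intermediate
3 | 1,3-bis(benzyloxy)-4-bromo-2-methoxybenzene | COc1c(OCc2ccccc2)ccc(Br)c1OCc1ccccc1 | intermediate
4 | 4-(benzyloxy)-2-hydroxybenzaldehyde | O=Cc1ccc(OCc2ccccc2)cc1O | starting material
5 | [2,4-bis(benzyloxy)-3-methoxyphenyl]lithium | COc1c(OCc2ccccc2)ccc([Li])c1OCc1ccccc1 | intermediate
6 | sodium 5-(benzyloxy)-2-formylphenolate | O=Cc1ccc(OCc2ccccc2)cc1[O-].[Na+] | intermediate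
7 | racemic 5-(benzyloxy)-2-{[2,4-bis(benzyloxy)-3-methoxyphenyl](hydroxy)methyl}phenol | COc1c(OCc2ccccc2)ccc(C(O)c2ccc(OCc3ccccc3)cc2O)c1OCc1ccccc1 | intermediate
8 | racemic 5-(benzyloxy)-2-{[2,4-bis(benzyloxy)-3-methoxyphenyl](ethoxy)methyl}phenol | COc1c(OCc2ccccc2)ccc(C(OCC)c2ccc(OCc3ccccc3)cc2O)c1OCc1ccccc1 | intermediate
9 | (E)-2-phenylethenylboronic acid | OB(O)/C=C/c1ccccc1 | starting material
10 | diethyl (E)-2-phenylethenylboronate | CCOB(OCC)/C=C/c1ccccc1 | intermediate
11 | (6E)-3-(benzyloxy)-6-{[2,4-bis(benzyloxy)-3-methoxyphenyl]methylidene}cyclohexa-2,4-dien-1-one | O=C1C=C(OCc2ccccc2)C=C/C1=C\c1ccc(OCc2ccccc2)c(OC)c1OCc1ccccc1 | intermediate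
12 | 5-(benzyloxy)-2-{(1S,2E)-1-[2,4-bis(benzyloxy)-3-methoxyphenyl]-3-phenylprop-2-en-1-yl}phenol | COc1c(OCc2ccccc2)ccc([C@@H](/C=C/c2ccccc2)c2ccc(OCc3ccccc3)cc2O)c1OCc1ccccc1 | intermediate
13 | 3,4-bis(benzyloxy)benzoic acid | O=C(O)c1ccc(OCc2ccccc2)c(OCc2ccccc2)c1 | starting material
14 | 5-(benzyloxy)-2-{(1S,2E)-1-[2,4-bis(benzyloxy)-3-methoxyphenyl]-3-phenylprop-2-en-1-yl}phenyl 3,4-bis(benzyloxy)benzoate | COc1c(OCc2ccccc2)ccc([C@@H](/C=C/c2ccccc2)c2ccc(OCc3ccccc3)cc2OC(=O)c2ccc(OCc3ccccc3)c(OCc3ccccc3)c2)c1OCc1ccccc1 | intermediate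
15 | 4-(benzyloxy)-2-({1-[3,4-bis(benzyloxy)phenyl]ethenyl}oxy)-1-{(1S,2E)-1-[2,4-bis(benzyloxy)-3-methoxyphenyl]-3-phenylprop-2-en-1-yl}benzene | COc1c(OCc2ccccc2)ccc([C@@H](/C=C/c2ccccc2)c2ccc(OCc3ccccc3)cc2OC(=C)c2ccc(OCc3ccccc3)c(OCc3ccccc3)c2)c1OCc1ccccc1 | intermediate
16 | (4S)-7-(benzyloxy)-2-[3,4-bis(benzyloxy)phenyl]-4-[2,4-bis(benzyloxy)-3-methoxyphenyl]-4H-chromene | COc1c(OCc2ccccc2)ccc([C@@H]2c3ccc(OCc4ccccc4)cc3OC(c3ccc(OCc4ccccc4)c(OCc4ccccc4)c3)=C2)c1OCc1ccccc1 | intermediate
17 | C3 alkylborane, BH2 in place of the hydroxyl of 18, on the face opposite the C4 aryl group and trans to the C2 aryl group | COc1c(OCc2ccccc2)ccc([C@@H]2c3ccc(OCc4ccccc4)cc3O[C@H](c3ccc(OCc4ccccc4)c(OCc4ccccc4)c3)[C@H]2B)c1OCc1ccccc1 | intermediate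
18 | (2R,3S,4S)-7-(benzyloxy)-2-[3,4-bis(benzyloxy)phenyl]-4-[2,4-bis(benzyloxy)-3-methoxyphenyl]-3,4-dihydro-2H-chromen-3-ol | COc1c(OCc2ccccc2)ccc([C@@H]2c3ccc(OCc4ccccc4)cc3O[C@H](c3ccc(OCc4ccccc4)c(OCc4ccccc4)c3)[C@H]2O)c1OCc1ccccc1 | intermediate
19 | (2R,3S,4R)-2-(3,4-dihydroxyphenyl)-4-(2,4-dihydroxy-3-methoxyphenyl)-3,4-dihydro-2H-chromene-3,7-diol | COc1c(O)ccc([C@@H]2c3ccc(O)cc3O[C@H](c3ccc(O)c(O)c3)[C@H]2O)c1O | target

Total step count: 9. Longest linear sequence: 9 steps (1 to 19 through 2, 3, 8, 12, 14, 15, 16 and 18).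

Steps most likely to fail

Step 7. The ruthenium alkylidene may fail to engage the hindered, electron-rich enol ether. Ruthenium hydrides may also shift the double bond and erode the C4 configuration. The fallback closes the same bond by intramolecular carbonyl olefination instead of olefin metathesis, and it sets out from 14.
- Ethenolysis (ethylene 1 atm, RuCl2(=CH-C6H4-2-OiPr)(H2IMes), second-generation Hoveyda–Grubbs catalyst, toluene, 40 °C) trims the styryl group to the vinyl ester 5-(benzyloxy)-2-{(1S)-1-[2,4-bis(benzyloxy)-3-methoxyphenyl]prop-2-en-1-yl}phenyl 3,4-bis(benzyloxy)benzoate F1.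
- The reduced titanium ethylidene reagent made from TiCl4, Zn, PbCl2 (cat.), TMEDA and CH3CHBr2 in THF/CH2Cl2 (Takai–Utimoto type olefinic ester cyclisation) then exchanges with the vinyl group.
- The resulting titanium alkylidene at C3 olefinates the ester carbonyl. The fallback comes back to the route at 16 and bypasses 15.

Step 4. Uncatalysed styryl transfer to the strongly stabilised o-quinone methide may compete and lower the enantiomeric purity, or the o-quinone methide may self-condense. The fallback replaces catalysis by resolution and sets out from 8.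
- Boronate 10 with achiral 2,2'-biphenol as catalyst gives the racemic styryl phenol F2.
- Acylation with (1S,4R)-camphanic chloride (Et3N, DMAP, CH2Cl2) gives the diastereomeric camphanate pair F3.
- Crystallisation or chromatography gives the single (S)-methine camphanate F4.
- LiOH in THF/H2O frees the phenol, and the fallback comes back to the route at 12.

Step 8. The alkylborane may lose the ring aryloxide by β-elimination, which opens ring C, or the facial bias may be insufficient. The fallback uses epoxidation and reductive opening and sets out from 16.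
- Dimethyldioxirane (acetone/CH2Cl2, −78 to 0 °C) should give the 2,3-epoxide with its oxygen on the face opposite the C4 aryl group F5.
- i-Bu2AlH (CH2Cl2, −78 °C) binds the epoxide oxygen, the C2–O bond ionises to the O1- and aryl-stabilised cation, and hydride is delivered to C2 from the same face.
- This gives the same 2,3-trans-3,4-trans alcohol, and the fallback comes back to the route at 18.

Further compounds
F1 | step 7 | 5-(benzyloxy)-2-{(1S)-1-[2,4-bis(benzyloxy)-3-methoxyphenyl]prop-2-en-1-yl}phenyl 3,4-bis(benzyloxy)benzoate | COc1c(OCc2ccccc2)ccc([C@@H](C=C)c2ccc(OCc3ccccc3)cc2OC(=O)c2ccc(OCc3ccccc3)c(OCc3ccccc3)c2)c1OCc1ccccc1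
F2 | step 4 | racemic 5-(benzyloxy)-2-{(2E)-1-[2,4-bis(benzyloxy)-3-methoxyphenyl]-3-phenylprop-2-en-1-yl}phenol | COc1c(OCc2ccccc2)ccc(C(/C=C/c2ccccc2)c2ccc(OCc3ccccc3)cc2O)c1OCc1ccccc1
F3 | step 4 | (1S,4R)-camphanates of F2, pair of diastereomers at the methine | COc1c(OCc2ccccc2)ccc(C(/C=C/c2ccccc2)c2ccc(OCc3ccccc3)cc2OC(=O)[C@@]23CC[C@@](C)(C(=O)O2)C3(C)C)c1OCc1ccccc1
F4 | step 4 | (1S,4R)-camphanate of 12, single (S)-methine diastereomer | COc1c(OCc2ccccc2)ccc([C@@H](/C=C/c2ccccc2)c2ccc(OCc3ccccc3)cc2OC(=O)[C@@]23CC[C@@](C)(C(=O)O2)C3(C)C)c1OCc1ccccc1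
F5 | step 8 | 2,3-epoxide of 16, oxirane oxygen on the face opposite the C4 aryl group | COc1c(OCc2ccccc2)ccc([C@@H]2c3ccc(OCc4ccccc4)cc3O[C@@]3(c4ccc(OCc5ccccc5)c(OCc5ccccc5)c4)O[C@@H]23)c1OCc1ccccc1
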